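## Analysis of the target

Target 44 is a linear, achiral hexamer of oxygenated benzene rings (A to F along the chain) joined by five diaryl ether oxygens. It carries fifteen free phenolic hydroxyls and no stereocentre, so the whole problem is connectivity and handling. Ring A is a 2,4,6-trihydroxyphenyl ether, rings B and D are 1,4-bis(aryloxy)benzenes whose two hydroxyls flank one ether carbon, rings C and E are pentaoxygenated with two neighbouring ether oxygens beside three neighbouring hydroxyls, and ring F is a 3,4,5-trihydroxyphenyl ether. The free polyphenol contains pyrogallol and hydroxyquinol units that oxidise in air, above all under base, so every hydroxyl has to travel as an ether that is removed under neutral conditions in the last step. The difficulty lies in the ether bonds: each of the five oxygens sits on at least one ring carbon flanked by two further oxygen-bearing carbons, so each conventional C–O coupling has to join a doubly ortho-substituted, electron-rich partner. In addition the six rings are so alike that a misplaced oxygen would give an isomer that is hard to tell apart. The strategy rests on ring D. Numbered from the carbon bonded to the ring C oxygen, C1 and C4 carry the two aryloxy groups para to each other, C3 and C5 carry hydroxyls and C2 and C6 hydrogen. This is the pattern that results when the two carbons of an oxygen-substituted alkyne (C1, C2) are inserted into the four-carbon unit of a 3-alkoxy-4-aryloxycyclobutenone (C3 to C6).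

## Retrosynthetic reasoning

In rings C and E the ether carbon next to a benzyloxy-bearing carbon is called "inner" and the one next to C–H "outer".

**44 to 43.** The fifteen O–benzyl bonds are cut last. Benzyl ethers survive bases, organolithiums at low temperature, copper catalysis, peracid and heat, and they fall off together under neutral hydrogenolysis, so the air-sensitive polyphenol 44 is handled only once. The single free hydroxyl of 43 needs no protection.

**43 to 23 and 40.** Ring D is cut at C2–C3 and C6–C1. This divides the hexamer into an ABC half (ynol ether 23, eight benzyl groups) and an EF half (cyclobutenone 40, seven benzyl groups) of similar size. The cut is placed here because both ring D oxygens would otherwise need couplings at flanked carbons: the D–E oxygen sits between the two ring D hydroxyls and the C–D oxygen on the inner carbon of ring C. In 23 and 40 both oxygens are already attached, to an alkyne carbon and to the sp3 carbon of the four-membered ring, so the forward step forms only C–C bonds. It has to deliver one regiochemistry: the alkyne CH carbon must bond to the carbonyl carbon of 40 and the oxygen-bearing alkyne carbon to its vinylic CH.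

**40 to 35 and 38.** The four-membered ring is cut into ketene 39, released from acid chloride 35, and benzyl ethynyl ether 38. Ketene–ynol ether cycloaddition puts the benzyloxy group at C3 and the aryloxy carbon at C4. 38 goes back through dichlorovinyl ether 36 to benzyl alcohol 7 and trichloroethylene 20. 35 goes back through acid 34 and ester 33 to EF phenol 31 and ethyl bromoacetate 32, that is, to a simple O-alkylation of the outer hydroxyl of ring E.

**31 to 27 and 28.** The E–F ether is cut so that the flanked inner carbon of ring E is the electrophile (bromide 28, ortho to a formyl group) and the unhindered ring F phenol 27 the nucleophile. The formyl group of coupling product 29 then becomes the outer hydroxyl of 31 by Baeyer–Villiger oxidation. It thus serves twice, as activator of the coupling and as masked phenol. Both 27 and 28 come from one aldehyde, 25, made from 24.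

**23 to 19 and 20.** The O–C(sp) bond is cut. The ynol ether is made from ABC phenol 19 through dichlorovinyl ether 21, which needs only a small electrophile at the hindered inner oxygen of ring C.

**19 to 12 and 16.** The B–C ether is cut with the hindered AB phenol 12 as nucleophile and bromo aldehyde 16 as electrophile. In 16 the bromine is at the outer carbon and the formyl group at the inner carbon, so coupling followed by Baeyer–Villiger oxidation of 17 gives exactly the inner hydroxyl needed for 23. 16 is reached from bromide 14 (from 13) by deprotonation at the only type of ring C–H, which lies between bromine and a benzyloxy group.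

**12 to 5 and 9.** The A–B ether is cut with the doubly flanked ring A phenol 5 as nucleophile and the para-formyl bromide 9 as electrophile. Oxidation of 10 turns the formyl carbon into the ring B hydroxyl between the two benzyloxy groups. 5 comes from 1 through aldehyde 3, and 9 from 6 and 7 by fluoride displacement.

The same two-step motif, coupling at a bromide activated by an ortho or para formyl group and then conversion of that formyl group into the next phenol, builds all three conventional ether bonds. The risk of the route is thereby concentrated in the ring D construction.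

## Alternatives that were turned down

**Alternative 1:** Ring B is disconnected at both its ether bonds, and both are made by nucleophilic aromatic substitution on a π-complexed dichloroarene.
- *Forward key step:* The cationic complex A2, (η5-C5H5)Ru(η6-arene) hexafluorophosphate of divalent ruthenium with 1,4-dichloro-2,6-bis(methoxymethoxy)benzene, would take up the phenoxide of 5 at the unhindered chloride. It would then take up the phenoxide of the CDEF tetramer A3 at the chloride between the two methoxymethyl ethers. Irradiation in a nitrile solvent would release the bis(methoxymethyl) hexamer A1.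
- *For it:* π-Complexation makes even an alkoxy-rich chloroarene reactive toward phenoxides near room temperature. The bond to the doubly flanked ring B carbon would thus be made under milder and better precedented conditions than the key step chosen here. On this point the alternative is the stronger one.
- *Against it:* It consumes a full equivalent of ruthenium, needs a second protecting-group type with an acidic removal, and the order of the two substitutions in one flask rests only on a rate difference. More seriously, A3 already contains the C–D and D–E ether bonds, which are of the same hindered kind. The alternative therefore solves one ring and moves the hardest couplings into the preparation of A3. The assembly is 1 + 1 + 4, and the last substitution sends a four-ring nucleophile to the most hindered carbon.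
- *Comparison:* The chosen strategy builds ring D itself with both oxygens in place, without stoichiometric metal, from two halves of similar size.

**Alternative 2:** Ring B is cut at C2–C3 and C5–C6 into two three-carbon pieces.
- *Forward key step:* Aminoacrolein A5 (a masked 2-aryloxymalondialdehyde) and 1,3-bis(benzyloxy)acetone A6 would condense twice under alkoxide base and aromatise to the AB phenol A4, which is identical with 12.
- *For it:* It is metal-free and cheap, the ring A oxygen is attached by alkylation, and the symmetry of A6 leaves no regiochemical choice. In these respects it equals the chosen strategy and is operationally simpler than a benzannulation.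
- *Against it:* The ring-forming step yields only a two-ring fragment, which this route reaches as 12 in five steps by an activated coupling. Four ether bonds, among them all those at rings C, D and E, remain. A5 would have to come from an aryloxyacetic acid by double formylation with a chloroiminium reagent, and under those conditions the tris(benzyloxy)phenyl ring with its two free activated positions is itself formylated (compare step 1). The enolate of A6 can lose benzyloxide or self-condense.
- *Comparison:* The chosen strategy spends its ring construction where it replaces two hindered couplings and joins the two halves.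

**Alternative 3:** Ring A is made last by cutting its two C–C bonds between the hydroxyl-bearing carbons next to the ether carbon and the ester-bearing carbons.
- *Forward key step:* Aryloxymalonate A8 of the BCDEF pentamer and dimethyl 3-oxopentanedioate A9 would undergo Claisen and then Dieckmann condensation under methoxide to give isophthalate A7 with ring A closed as a free triol. Ester hydrolysis, double decarboxylation and hydrogenolysis would follow.
- *For it:* The three ring A hydroxyls need no protecting groups and their positions are fixed by symmetry. In protecting-group economy it is stronger than the chosen route.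
- *Against it:* The plan is fully linear. A8 requires the five-ring chain, that is, four successive couplings at flanked carbons, which are the actual problem. The ring-forming step comes last, on the most valuable intermediate, under hot alkoxide. A8 is first deprotonated at its aryloxy-bearing carbon, which blunts both ester groups as acylating agents. Two further steps on an air-sensitive free phloroglucinol are then needed.
- *Comparison:* The chosen strategy is convergent, with two halves of ten and eleven steps, and its one uncertain step can be tested as soon as both halves are in hand.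

Key step: step 23

## Route

Assumption: compounds 1, 6, 7, 13, 20, 24 and 32 are taken as catalogue chemicals; the target has no stereocentre, and the one stereocentre of 40 (and 42) is racemic and disappears in step 23.

Abbreviations used in names:
- ArABC = 2,3,4-tris(benzyloxy)-6-{2,6-bis(benzyloxy)-4-[2,4,6-tris(benzyloxy)phenoxy]phenoxy}phenyl
- ArEF = 3,4,5-tris(benzyloxy)-2-[3,4,5-tris(benzyloxy)phenoxy]phenyl

Step 1
Reactants: 1 1,3,5-tris(benzyloxy)benzene
Product: 3 2,4,6-tris(benzyloxy)benzaldehyde, via iminium chloride 2 (not isolated)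
Conditions: POCl3, DMF, 0 °C → rt; then ice–water
Reagents that add atoms: N,N-dimethylformamide CN(C)C=O (formyl carbon); water O (carbonyl oxygen)
Why: Vilsmeier–Haack formylation; the phloroglucinol triether is highly reactive toward the chloroiminium ion and its three free positions are equivalent, so one aldehyde should result after hydrolysis of 2.

Step 2
Reactants: 3 2,4,6-tris(benzyloxy)benzaldehyde
Product: 5 2,4,6-tris(benzyloxy)phenol, via aryl formate 4 (not isolated)
Conditions: mCPBA, CH2Cl2, 0 °C → rt; then cat. K2CO3, MeOH, rt, Ar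
Reagents that add atoms: 3-chloroperoxybenzoic acid O=C(OO)c1cccc(Cl)c1
Why: Baeyer–Villiger oxidation; the trialkoxyaryl group migrates in preference to hydrogen, and the phenol is freed by methanolysis of 4 only after the peracid has been consumed.

Step 3
Reactants: 6 4-bromo-2,6-difluorobenzaldehyde; 7 benzyl alcohol
Product: 9 2,6-bis(benzyloxy)-4-bromobenzaldehyde, via monofluoride 8 (not isolated)
Conditions: 7 (2.2 equiv), NaH, THF, 0 °C → 40 °C
Reagents that add atoms: none
Why: Nucleophilic aromatic substitution (addition–elimination); both fluorines are ortho to the formyl group and fluoride leaves far faster than the para bromide, which is kept for step 4.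

Step 4
Reactants: 5 2,4,6-tris(benzyloxy)phenol; 9 2,6-bis(benzyloxy)-4-bromobenzaldehyde
Product: 10 2,6-bis(benzyloxy)-4-[2,4,6-tris(benzyloxy)phenoxy]benzaldehyde (AB aldehyde)
Conditions: CuI (10 mol%), picolinic acid (20 mol%), K3PO4, DMSO, 90 °C, Ar
Reagents that add atoms: none
Why: Ullmann-type O-arylation under monovalent copper catalysis; the bromide is unhindered and para to the formyl group, which offsets the 2,6-disubstitution of phenoxide 5.

Step 5
Reactants: 10 AB aldehyde
Product: 12 2,6-bis(benzyloxy)-4-[2,4,6-tris(benzyloxy)phenoxy]phenol (AB phenol), via aryl formate 11 (not isolated)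
Conditions: mCPBA, CH2Cl2, 0 °C → rt; then cat. K2CO3, MeOH–THF, rt, Ar
Reagents that add atoms: 3-chloroperoxybenzoic acid O=C(OO)c1cccc(Cl)c1
Why: Baeyer–Villiger oxidation; the migrating ring carries two ortho alkoxy groups and a para aryloxy group, so the formyl carbon becomes the ring B hydroxyl between the two benzyloxy groups.

Step 6
Reactants: 13 5-bromobenzene-1,2,3-triol
Product: 14 5-bromo-1,2,3-tris(benzyloxy)benzene
Conditions: BnBr, K2CO3, DMF, 60 °C, Ar
Reagents that add atoms: benzyl bromide BrCc1ccccc1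
Why: Williamson ether synthesis at the three phenolic hydroxyls; air is excluded because the pyrogallol anion oxidises easily.

Step 7
Reactants: 14 5-bromo-1,2,3-tris(benzyloxy)benzene
Product: 16 2,3,4-tris(benzyloxy)-6-bromobenzaldehyde, via aryllithium 15 (not isolated)
Conditions: LiN(i-Pr)2 (1.1 equiv), THF, −78 °C; DMF, −78 → 0 °C; 1 M HCl
Reagents that add atoms: N,N-dimethylformamide CN(C)C=O
Why: Directed ortho-metalation and formylation; the only kind of ring C–H lies between bromine and a benzyloxy group, and a lithium amide removes it at −78 °C without bromine–lithium exchange or benzylic deprotonation.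

Step 8
Reactants: 12 AB phenol; 16 2,3,4-tris(benzyloxy)-6-bromobenzaldehyde
Product: 17 ArABC-carbaldehyde (ABC aldehyde; formyl group between a benzyloxy group and the ring B oxygen)
Conditions: CuI (20 mol%), picolinic acid (40 mol%), K3PO4, DMSO, 100 °C, Ar
Reagents that add atoms: none
Why: Ullmann-type O-arylation; the bromide is ortho to the formyl group, the classical activated case, and has hydrogen on its other side, so the hindered phenoxide of 12 should be accommodated.

Step 9
Reactants: 17 ABC aldehyde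
Product: 19 ArABC-OH (ABC phenol), via aryl formate 18 (not isolated)
Conditions: mCPBA, CH2Cl2, 0 °C → rt; then cat. K2CO3, MeOH–THF, rt, Ar
Reagents that add atoms: 3-chloroperoxybenzoic acid O=C(OO)c1cccc(Cl)c1
Why: Baeyer–Villiger oxidation; the formyl carbon, flanked by benzyloxy and aryloxy groups, becomes the inner ring C hydroxyl that will be the ring D ether oxygen.

Step 10
Reactants: 19 ABC phenol; 20 trichloroethylene
Product: 21 ArABC (E)-1,2-dichlorovinyl ether
Conditions: 20 (1.5 equiv), K2CO3, DMF, 70 °C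
Reagents that add atoms: none
Why: Vinylic substitution of trichloroethylene by a phenoxide (elimination to dichloroacetylene, then anti addition), the standard entry to aryl 1,2-dichlorovinyl ethers; the small electrophile reaches the hindered oxygen.

Step 11
Reactants: 21 ArABC (E)-1,2-dichlorovinyl ether
Product: 23 ArABC ethynyl ether (ABC ynol ether), via lithium acetylide 22 (not isolated)
Conditions: n-BuLi (2.2 equiv), THF, −78 °C; MeOH, −78 → 0 °C; used at once
Reagents that add atoms: none
Why: Dehydrochlorination to the chloroalkyne and chlorine–lithium exchange, the usual ynol ether synthesis from 1,2-dichlorovinyl ethers; both are fast at −78 °C, and protonation of 22 gives the terminal ynol ether.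

Step 12
Reactants: 24 3,4,5-trihydroxybenzaldehyde
Product: 25 3,4,5-tris(benzyloxy)benzaldehyde
Conditions: BnBr, K2CO3, DMF, 60 °C, Ar
Reagents that add atoms: benzyl bromide BrCc1ccccc1
Why: Williamson ether synthesis at the three phenolic hydroxyls.

Step 13
Reactants: 25 3,4,5-tris(benzyloxy)benzaldehyde
Product: 27 3,4,5-tris(benzyloxy)phenol, via aryl formate 26 (not isolated)
Conditions: mCPBA, CH2Cl2, 0 °C → rt; then cat. K2CO3, MeOH, rt, Ar
Reagents that add atoms: 3-chloroperoxybenzoic acid O=C(OO)c1cccc(Cl)c1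
Why: Baeyer–Villiger oxidation; the para benzyloxy group makes aryl migration faster than hydride migration.

Step 14
Reactants: 25 3,4,5-tris(benzyloxy)benzaldehyde
Product: 28 3,4,5-tris(benzyloxy)-2-bromobenzaldehyde
Conditions: NBS, MeCN, rt, dark
Reagents that add atoms: N-bromosuccinimide O=C1CCC(=O)N1Br
Why: Electrophilic aromatic bromination; the two free positions are equivalent and activated by ortho and para benzyloxy groups, while the benzyl rings are far less reactive.

Step 15
Reactants: 27 3,4,5-tris(benzyloxy)phenol; 28 3,4,5-tris(benzyloxy)-2-bromobenzaldehyde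
Product: 29 3,4,5-tris(benzyloxy)-2-[3,4,5-tris(benzyloxy)phenoxy]benzaldehyde (EF aldehyde)
Conditions: CuI (10 mol%), picolinic acid (20 mol%), K3PO4, DMSO, 90 °C, Ar
Reagents that add atoms: none
Why: Ullmann-type O-arylation; the flanked bromide is activated by the ortho formyl group and the phenol is unhindered, the same pairing used classically for 2-halo-3,4,5-trialkoxybenzoyl compounds.

Step 16
Reactants: 29 EF aldehyde
Product: 31 ArEF-OH (EF phenol), via aryl formate 30 (not isolated)
Conditions: mCPBA, CH2Cl2, 0 °C → rt; then cat. K2CO3, MeOH–THF, rt, Ar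
Reagents that add atoms: 3-chloroperoxybenzoic acid O=C(OO)c1cccc(Cl)c1
Why: Baeyer–Villiger oxidation; ortho aryloxy and para benzyloxy groups drive aryl migration and the outer ring E hydroxyl results.

Step 17
Reactants: 31 EF phenol; 32 ethyl bromoacetate
Product: 33 ethyl 2-(ArEF-oxy)acetate
Conditions: K2CO3, DMF, 50 °C
Reagents that add atoms: none
Why: Williamson O-alkylation of a phenoxide with a reactive α-halo ester.

Step 18
Reactants: 33 ethyl 2-(ArEF-oxy)acetate
Product: 34 2-(ArEF-oxy)acetic acid
Conditions: LiOH, THF–MeOH–H2O, rt; then 1 M HCl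
Reagents that add atoms: lithium hydroxide [Li+].[OH-]
Why: Ester saponification; benzyl and diaryl ethers are inert to hydroxide.

Step 19
Reactants: 34 2-(ArEF-oxy)acetic acid
Product: 35 2-(ArEF-oxy)acetyl chloride
Conditions: (COCl)2, cat. DMF, CH2Cl2, 0 °C → rt; evaporation, used crude
Reagents that add atoms: oxalyl chloride O=C(Cl)C(=O)Cl
Why: Acid chloride formation through the chloroiminium catalyst; no Lewis acid is present, so ring acylation should not occur.

Step 20
Reactants: 7 benzyl alcohol; 20 trichloroethylene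
Product: 36 benzyl (E)-1,2-dichlorovinyl ether
Conditions: KH, THF, 0 °C; then 20, 0 °C → rt
Reagents that add atoms: none
Why: Anti addition of the alkoxide to dichloroacetylene generated in the flask from trichloroethylene, which gives the E ether.

Step 21
Reactants: 36 benzyl (E)-1,2-dichlorovinyl ether
Product: 38 benzyl ethynyl ether, via lithium acetylide 37 (not isolated)
Conditions: n-BuLi (2.2 equiv), Et2O, −78 °C; MeOH, −78 °C; kept at or below 0 °C as a solution
Reagents that add atoms: none
Why: Same elimination and chlorine–lithium exchange as in step 11; 38 is kept cold because benzyl alkynyl ethers undergo a sigmatropic benzyl shift on warming.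

Step 22
Reactants: 35 2-(ArEF-oxy)acetyl chloride; 38 benzyl ethynyl ether
Product: 40 racemic 3-(benzyloxy)-4-(ArEF-oxy)cyclobut-2-en-1-one, via aryloxyketene 39 (not isolated)
Conditions: 38 (3 equiv), Et3N, Et2O–CH2Cl2, 0 °C → rt, slow addition of 35
Reagents that add atoms: none
Why: Ketene–ynol ether [2+2] cycloaddition; the nucleophilic CH terminus of 38 attacks the carbonyl carbon of ketene 39, which places benzyloxy at C3 and the aryloxy carbon at C4. The C4 stereocentre forms racemic and is destroyed in step 23.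

Step 23
Reactants: 23 ABC ynol ether; 40 3-(benzyloxy)-4-(ArEF-oxy)cyclobut-2-en-1-one
Product: 43 3-(benzyloxy)-5-(ArABC-oxy)-2-(ArEF-oxy)phenol, via vinylketene 41 (not isolated), via vinylcyclobutenone 42 (not isolated)
Conditions: PhMe (0.1 M in 23), 40 (1.3 equiv) added in portions, 80 °C then 110 °C, Ar; then K2CO3, MeOH–THF, rt
Reagents that add atoms: none
Why: Heating opens 40 by conrotatory 4π ring opening, the C4 aryloxy group turning outward, to the (Z)-vinylketene 41. The electron-rich CH terminus of ynol ether 23 attacks the ketene carbonyl carbon, and the [2+2] adduct 42 carries the ring C oxygen on the carbon bonded to the former vinylic CH of 40; this orientation is the one selectivity the step needs, and the oxygen lone pair of 23 secures it because it makes the CH terminus the only nucleophilic carbon. A second 4π opening of 42 gives a dienylketene whose ketene carbon and aryloxy-bearing terminus close ring D by thermal disrotatory 6π electrocyclisation, and tautomerisation of the cyclohexadienone gives the phenol. Outward rotation in the first opening leaves hydrogen, not the EF aryloxy group, on the inside of the cyclising triene, so the closure is not blocked. No stereocentre is formed. The closest known reaction type is the Danheiser benzannulation of cyclobutenones with alkoxy- and siloxyacetylenes, which gives resorcinol monoethers with this orientation. The oxygen of 23 is bonded to an aromatic carbon, so there is no C–H in the position needed for retro-ene loss of a ketene. The closing carbonate–methanol treatment returns any product that was O-acylated by 41.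

Step 24
Reactants: 43 3-(benzyloxy)-5-(ArABC-oxy)-2-(ArEF-oxy)phenol
Product: 44 target hexamer CNP0114537.0
Conditions: H2 (1 atm), 10% Pd/C, THF–MeOH, rt; filtration and evaporation under Ar
Reagents that add atoms: none
Why: Hydrogenolysis of the fifteen benzyl aryl ethers; diaryl ethers and the arene rings are untouched, and neutral conditions protect the oxidation-prone polyphenol.

## Compound list

1 | 1,3,5-tris(benzyloxy)benzene | c1c(OCc9ccccc9)cc(OCc9ccccc9)cc1OCc9ccccc9 | starting material
2 | N-[2,4,6-tris(benzyloxy)benzylidene]-N-methylmethanaminium chloride | C[N+](C)=Cc1c(OCc9ccccc9)cc(OCc9ccccc9)cc1OCc9ccccc9.[Cl-] | intermediate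
3 | 2,4,6-tris(benzyloxy)benzaldehyde | O=Cc1c(OCc9ccccc9)cc(OCc9ccccc9)cc1OCc9ccccc9 | intermediate
4 | 2,4,6-tris(benzyloxy)phenyl formate | O=COc1c(OCc9ccccc9)cc(OCc9ccccc9)cc1OCc9ccccc9 | intermediate
5 | 2,4,6-tris(benzyloxy)phenol | Oc1c(OCc9ccccc9)cc(OCc9ccccc9)cc1OCc9ccccc9 | intermediate
6 | 4-bromo-2,6-difluorobenzaldehyde | O=Cc1c(F)cc(Br)cc1F | starting material
7 | benzyl alcohol | OCc1ccccc1 | starting material
8 | 2-(benzyloxy)-4-bromo-6-fluorobenzaldehyde | O=Cc1c(F)cc(Br)cc1OCc9ccccc9 | intermediate
9 | 2,6-bis(benzyloxy)-4-bromobenzaldehyde | O=Cc1c(OCc9ccccc9)cc(Br)cc1OCc9ccccc9 | intermediate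
10 | 2,6-bis(benzyloxy)-4-[2,4,6-tris(benzyloxy)phenoxy]benzaldehyde | O=Cc2c(OCc9ccccc9)cc(Oc1c(OCc9ccccc9)cc(OCc9ccccc9)cc1OCc9ccccc9)cc2OCc9ccccc9 | intermediate
11 | 2,6-bis(benzyloxy)-4-[2,4,6-tris(benzyloxy)phenoxy]phenyl formate | O=COc2c(OCc9ccccc9)cc(Oc1c(OCc9ccccc9)cc(OCc9ccccc9)cc1OCc9ccccc9)cc2OCc9ccccc9 | intermediate
12 | 2,6-bis(benzyloxy)-4-[2,4,6-tris(benzyloxy)phenoxy]phenol | Oc2c(OCc9ccccc9)cc(Oc1c(OCc9ccccc9)cc(OCc9ccccc9)cc1OCc9ccccc9)cc2OCc9ccccc9 | intermediate
13 | 5-bromobenzene-1,2,3-triol | Oc1cc(Br)cc(O)c1O | starting material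
14 | 5-bromo-1,2,3-tris(benzyloxy)benzene | Brc1cc(OCc9ccccc9)c(OCc9ccccc9)c(OCc9ccccc9)c1 | intermediate
15 | [2,3,4-tris(benzyloxy)-6-bromophenyl]lithium | [Li]c1c(OCc9ccccc9)c(OCc9ccccc9)c(OCc9ccccc9)cc1Br | intermediate
16 | 2,3,4-tris(benzyloxy)-6-bromobenzaldehyde | O=Cc1c(OCc9ccccc9)c(OCc9ccccc9)c(OCc9ccccc9)cc1Br | intermediate
17 | 2,3,4-tris(benzyloxy)-6-{2,6-bis(benzyloxy)-4-[2,4,6-tris(benzyloxy)phenoxy]phenoxy}benzaldehyde | O=Cc3c(OCc9ccccc9)c(OCc9ccccc9)c(OCc9ccccc9)cc3Oc2c(OCc9ccccc9)cc(Oc1c(OCc9ccccc9)cc(OCc9ccccc9)cc1OCc9ccccc9)cc2OCc9ccccc9 | intermediate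
18 | ArABC formate | O=COc3c(OCc9ccccc9)c(OCc9ccccc9)c(OCc9ccccc9)cc3Oc2c(OCc9ccccc9)cc(Oc1c(OCc9ccccc9)cc(OCc9ccccc9)cc1OCc9ccccc9)cc2OCc9ccccc9 | intermediate
19 | 2,3,4-tris(benzyloxy)-6-{2,6-bis(benzyloxy)-4-[2,4,6-tris(benzyloxy)phenoxy]phenoxy}phenol (ArABC-OH) | Oc3c(OCc9ccccc9)c(OCc9ccccc9)c(OCc9ccccc9)cc3Oc2c(OCc9ccccc9)cc(Oc1c(OCc9ccccc9)cc(OCc9ccccc9)cc1OCc9ccccc9)cc2OCc9ccccc9 | intermediate
20 | trichloroethylene | ClC=C(Cl)Cl | starting material
21 | ArABC (E)-1,2-dichlorovinyl ether | Cl/C=C(/Cl)Oc3c(OCc9ccccc9)c(OCc9ccccc9)c(OCc9ccccc9)cc3Oc2c(OCc9ccccc9)cc(Oc1c(OCc9ccccc9)cc(OCc9ccccc9)cc1OCc9ccccc9)cc2OCc9ccccc9 | intermediate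
22 | [(ArABC-oxy)ethynyl]lithium | [Li]C#COc3c(OCc9ccccc9)c(OCc9ccccc9)c(OCc9ccccc9)cc3Oc2c(OCc9ccccc9)cc(Oc1c(OCc9ccccc9)cc(OCc9ccccc9)cc1OCc9ccccc9)cc2OCc9ccccc9 | intermediate
23 | ArABC ethynyl ether | C#COc3c(OCc9ccccc9)c(OCc9ccccc9)c(OCc9ccccc9)cc3Oc2c(OCc9ccccc9)cc(Oc1c(OCc9ccccc9)cc(OCc9ccccc9)cc1OCc9ccccc9)cc2OCc9ccccc9 | intermediate
24 | 3,4,5-trihydroxybenzaldehyde | O=Cc1cc(O)c(O)c(O)c1 | starting material
25 | 3,4,5-tris(benzyloxy)benzaldehyde | O=Cc1cc(OCc9ccccc9)c(OCc9ccccc9)c(OCc9ccccc9)c1 | intermediate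
26 | 3,4,5-tris(benzyloxy)phenyl formate | O=COc1cc(OCc9ccccc9)c(OCc9ccccc9)c(OCc9ccccc9)c1 | intermediate
27 | 3,4,5-tris(benzyloxy)phenol | Oc1cc(OCc9ccccc9)c(OCc9ccccc9)c(OCc9ccccc9)c1 | intermediate
28 | 3,4,5-tris(benzyloxy)-2-bromobenzaldehyde | O=Cc1cc(OCc9ccccc9)c(OCc9ccccc9)c(OCc9ccccc9)c1Br | intermediate
29 | 3,4,5-tris(benzyloxy)-2-[3,4,5-tris(benzyloxy)phenoxy]benzaldehyde | O=Cc5cc(OCc9ccccc9)c(OCc9ccccc9)c(OCc9ccccc9)c5Oc6cc(OCc9ccccc9)c(OCc9ccccc9)c(OCc9ccccc9)c6 | intermediate
30 | ArEF formate | O=COc5cc(OCc9ccccc9)c(OCc9ccccc9)c(OCc9ccccc9)c5Oc6cc(OCc9ccccc9)c(OCc9ccccc9)c(OCc9ccccc9)c6 | intermediate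
31 | 3,4,5-tris(benzyloxy)-2-[3,4,5-tris(benzyloxy)phenoxy]phenol (ArEF-OH) | Oc5cc(OCc9ccccc9)c(OCc9ccccc9)c(OCc9ccccc9)c5Oc6cc(OCc9ccccc9)c(OCc9ccccc9)c(OCc9ccccc9)c6 | intermediate
32 | ethyl bromoacetate | CCOC(=O)CBr | starting material
33 | ethyl 2-(ArEF-oxy)acetate | CCOC(=O)COc5cc(OCc9ccccc9)c(OCc9ccccc9)c(OCc9ccccc9)c5Oc6cc(OCc9ccccc9)c(OCc9ccccc9)c(OCc9ccccc9)c6 | intermediate
34 | 2-(ArEF-oxy)acetic acid | OC(=O)COc5cc(OCc9ccccc9)c(OCc9ccccc9)c(OCc9ccccc9)c5Oc6cc(OCc9ccccc9)c(OCc9ccccc9)c(OCc9ccccc9)c6 | intermediate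
35 | 2-(ArEF-oxy)acetyl chloride | ClC(=O)COc5cc(OCc9ccccc9)c(OCc9ccccc9)c(OCc9ccccc9)c5Oc6cc(OCc9ccccc9)c(OCc9ccccc9)c(OCc9ccccc9)c6 | intermediate
36 | benzyl (E)-1,2-dichlorovinyl ether | Cl/C=C(/Cl)OCc1ccccc1 | intermediate
37 | [(benzyloxy)ethynyl]lithium | [Li]C#COCc1ccccc1 | intermediate
38 | benzyl ethynyl ether | C#COCc1ccccc1 | intermediate
39 | (ArEF-oxy)ketene | O=C=COc5cc(OCc9ccccc9)c(OCc9ccccc9)c(OCc9ccccc9)c5Oc6cc(OCc9ccccc9)c(OCc9ccccc9)c(OCc9ccccc9)c6 | intermediate
40 | racemic 3-(benzyloxy)-4-(ArEF-oxy)cyclobut-2-en-1-one | O=C7C=C(OCc9ccccc9)C7Oc5cc(OCc9ccccc9)c(OCc9ccccc9)c(OCc9ccccc9)c5Oc6cc(OCc9ccccc9)c(OCc9ccccc9)c(OCc9ccccc9)c6 | intermediate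
41 | (Z)-3-(benzyloxy)-4-(ArEF-oxy)buta-1,3-dien-1-one | O=C=C/C(OCc9ccccc9)=C/Oc5cc(OCc9ccccc9)c(OCc9ccccc9)c(OCc9ccccc9)c5Oc6cc(OCc9ccccc9)c(OCc9ccccc9)c(OCc9ccccc9)c6 | intermediate
42 | racemic 3-(ArABC-oxy)-4-[(Z)-1-(benzyloxy)-2-(ArEF-oxy)vinyl]cyclobut-2-en-1-one | O=C7C=C(Oc3c(OCc9ccccc9)c(OCc9ccccc9)c(OCc9ccccc9)cc3Oc2c(OCc9ccccc9)cc(Oc1c(OCc9ccccc9)cc(OCc9ccccc9)cc1OCc9ccccc9)cc2OCc9ccccc9)C7/C(OCc9ccccc9)=C/Oc5cc(OCc9ccccc9)c(OCc9ccccc9)c(OCc9ccccc9)c5Oc6cc(OCc9ccccc9)c(OCc9ccccc9)c(OCc9ccccc9)c6 | intermediate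
43 | 3-(benzyloxy)-5-(ArABC-oxy)-2-(ArEF-oxy)phenol (pentadeca-O-benzyl hexamer, free ring D hydroxyl) | Oc4cc(Oc3c(OCc9ccccc9)c(OCc9ccccc9)c(OCc9ccccc9)cc3Oc2c(OCc9ccccc9)cc(Oc1c(OCc9ccccc9)cc(OCc9ccccc9)cc1OCc9ccccc9)cc2OCc9ccccc9)cc(OCc9ccccc9)c4Oc5cc(OCc9ccccc9)c(OCc9ccccc9)c(OCc9ccccc9)c5Oc6cc(OCc9ccccc9)c(OCc9ccccc9)c(OCc9ccccc9)c6 | intermediate
44 | CNP0114537.0, the pentadecahydroxy hexamer (43 with all benzyl groups replaced by hydrogen) | Oc1cc(O)c(Oc2cc(O)c(Oc3cc(O)c(O)c(O)c3Oc3cc(O)c(Oc4cc(O)c(O)c(O)c4Oc4cc(O)c(O)c(O)c4)c(O)c3)c(O)c2)c(O)c1 | target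

## Step count and weak points

Total: 24 steps. Longest linear sequence: 10 steps (1 → 3 → 5 → 10 → 12 → 17 → 19 → 21 → 23 → 43 → 44; the line from 24 through 25, 27 or 28, 29, 31, 33, 34, 35, 40, 43 to 44 is equally long).

**Step 23 (key step).**
- *What may go wrong:* Capture of vinylketene 41 by 23 is bimolecular between two large partners at low concentration, and an aryloxy alkyne is a weaker nucleophile than the alkoxy and siloxy alkynes usually used. 41 may therefore be lost by dimerisation, by acylation of product phenol or by unproductive reclosure, while 23 slowly oligomerises on long heating.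
- *Fallback:* Ring construction at the centre is given up for stepwise ether synthesis from phenol 19 with building blocks already in the route.
  - Copper-catalysed coupling of 19 with bromo aldehyde 9 should give the ABCD aldehyde F1.
  - Baeyer–Villiger oxidation through the ABCD formate F2 and methanolysis should give the ABCD phenol F3.
  - Coupling of F3 with bromo aldehyde 16 should give the ABCDE aldehyde F4.
  - Oxidation through the ABCDE formate F5 should give the ABCDE phenol F6.
  - Coupling of F6 with bromide 14, the least activated coupling of this sequence, should give the hexadeca-O-benzyl hexamer F7.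
  - Hydrogenolysis of F7 rejoins the route at target 44.

**Step 22.**
- *What may go wrong:* The terminal benzyl ynol ether 38 may be lost by polymerisation or by sigmatropic benzyl shift before it meets ketene 39, and 39 may then dimerise.
- *Fallback:* It sets out from lithium acetylide 37. Trapping with Me3SiCl gives benzyl (trimethylsilyl)ethynyl ether F8, which can be purified and stored. Cycloaddition of F8 with ketene 39 should give the 2-silylcyclobutenone F9. Protodesilylation (Bu4NF–AcOH, THF, 0 °C) returns to the route at 40.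

**Step 11.**
- *What may go wrong:* n-BuLi may deprotonate benzylic or ring positions of the eight benzyl ethers (leading to Wittig rearrangement) in competition with the chlorine–lithium exchange, and the ynol ether may be hydrated on work-up.
- *Fallback:* It sets out from phenol 19. Vinylation with (Z)-1,2-dichloroethylene under KOH in DMSO (through chloroacetylene) gives the ArABC (Z)-2-chlorovinyl ether F10. Dehydrochlorination with LiN(i-Pr)2 (2.2 equiv, THF, −78 °C), which needs no halogen–metal exchange, returns to the route at acetylide 22 and, after protonation, at 23.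

**Step 8.**
- *What may go wrong:* The doubly ortho-substituted phenoxide of 12 may couple slowly, so that protodebromination of 16 and copper-mediated oxidation of the phenol take over.
- *Fallback:* It sets out from phenol 27. Magnesium-mediated ortho-formylation (MgCl2, Et3N, paraformaldehyde) gives 2,3,4-tris(benzyloxy)-6-hydroxybenzaldehyde F11. Triflation (Tf2O, pyridine) gives the aryl triflate F12. Coupling of F12 with 12 under zerovalent palladium catalysis (Pd2(dba)3, t-BuXPhos, K3PO4, toluene, 100 °C) returns to the route at 17.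

**Step 7.**
- *What may go wrong:* Aryllithium 15 may lose LiBr to an aryne before it is formylated, or deprotonation may be incomplete.
- *Fallback:* It sets out from 14. Bromination (NBS, MeCN) gives 1,2,3-tris(benzyloxy)-4,5-dibromobenzene F13. Bromine–magnesium exchange with i-PrMgCl·LiCl at the bromine next to the benzyloxy group (THF, −20 °C) gives the arylmagnesium chloride F14. Formylation of F14 with DMF returns to the route at 16.

## Further compounds

F1 | step 23 | 2,6-bis(benzyloxy)-4-(ArABC-oxy)benzaldehyde | O=Cc4c(OCc9ccccc9)cc(Oc3c(OCc9ccccc9)c(OCc9ccccc9)c(OCc9ccccc9)cc3Oc2c(OCc9ccccc9)cc(Oc1c(OCc9ccccc9)cc(OCc9ccccc9)cc1OCc9ccccc9)cc2OCc9ccccc9)cc4OCc9ccccc9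
F2 | step 23 | 2,6-bis(benzyloxy)-4-(ArABC-oxy)phenyl formate | O=COc4c(OCc9ccccc9)cc(Oc3c(OCc9ccccc9)c(OCc9ccccc9)c(OCc9ccccc9)cc3Oc2c(OCc9ccccc9)cc(Oc1c(OCc9ccccc9)cc(OCc9ccccc9)cc1OCc9ccccc9)cc2OCc9ccccc9)cc4OCc9ccccc9
F3 | step 23 | 2,6-bis(benzyloxy)-4-(ArABC-oxy)phenol | Oc4c(OCc9ccccc9)cc(Oc3c(OCc9ccccc9)c(OCc9ccccc9)c(OCc9ccccc9)cc3Oc2c(OCc9ccccc9)cc(Oc1c(OCc9ccccc9)cc(OCc9ccccc9)cc1OCc9ccccc9)cc2OCc9ccccc9)cc4OCc9ccccc9
F4 | step 23 | 2,3,4-tris(benzyloxy)-6-[2,6-bis(benzyloxy)-4-(ArABC-oxy)phenoxy]benzaldehyde | O=Cc5c(OCc9ccccc9)c(OCc9ccccc9)c(OCc9ccccc9)cc5Oc4c(OCc9ccccc9)cc(Oc3c(OCc9ccccc9)c(OCc9ccccc9)c(OCc9ccccc9)cc3Oc2c(OCc9ccccc9)cc(Oc1c(OCc9ccccc9)cc(OCc9ccccc9)cc1OCc9ccccc9)cc2OCc9ccccc9)cc4OCc9ccccc9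
F5 | step 23 | 2,3,4-tris(benzyloxy)-6-[2,6-bis(benzyloxy)-4-(ArABC-oxy)phenoxy]phenyl formate | O=COc5c(OCc9ccccc9)c(OCc9ccccc9)c(OCc9ccccc9)cc5Oc4c(OCc9ccccc9)cc(Oc3c(OCc9ccccc9)c(OCc9ccccc9)c(OCc9ccccc9)cc3Oc2c(OCc9ccccc9)cc(Oc1c(OCc9ccccc9)cc(OCc9ccccc9)cc1OCc9ccccc9)cc2OCc9ccccc9)cc4OCc9ccccc9
F6 | step 23 | 2,3,4-tris(benzyloxy)-6-[2,6-bis(benzyloxy)-4-(ArABC-oxy)phenoxy]phenol | Oc5c(OCc9ccccc9)c(OCc9ccccc9)c(OCc9ccccc9)cc5Oc4c(OCc9ccccc9)cc(Oc3c(OCc9ccccc9)c(OCc9ccccc9)c(OCc9ccccc9)cc3Oc2c(OCc9ccccc9)cc(Oc1c(OCc9ccccc9)cc(OCc9ccccc9)cc1OCc9ccccc9)cc2OCc9ccccc9)cc4OCc9ccccc9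
F7 | step 23 | 1,2,3-tris(benzyloxy)-5-{2,3,4-tris(benzyloxy)-6-[2,6-bis(benzyloxy)-4-(ArABC-oxy)phenoxy]phenoxy}benzene (hexadeca-O-benzyl hexamer) | c6c(OCc9ccccc9)c(OCc9ccccc9)c(OCc9ccccc9)cc6Oc5c(OCc9ccccc9)c(OCc9ccccc9)c(OCc9ccccc9)cc5Oc4c(OCc9ccccc9)cc(Oc3c(OCc9ccccc9)c(OCc9ccccc9)c(OCc9ccccc9)cc3Oc2c(OCc9ccccc9)cc(Oc1c(OCc9ccccc9)cc(OCc9ccccc9)cc1OCc9ccccc9)cc2OCc9ccccc9)cc4OCc9ccccc9
F8 | step 22 | benzyl (trimethylsilyl)ethynyl ether | C[Si](C)(C)C#COCc1ccccc1
F9 | step 22 | racemic 3-(benzyloxy)-4-(ArEF-oxy)-2-(trimethylsilyl)cyclobut-2-en-1-one | O=C7C([Si](C)(C)C)=C(OCc9ccccc9)C7Oc5cc(OCc9ccccc9)c(OCc9ccccc9)c(OCc9ccccc9)c5Oc6cc(OCc9ccccc9)c(OCc9ccccc9)c(OCc9ccccc9)c6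
F10 | step 11 | ArABC (Z)-2-chlorovinyl ether | Cl/C=C\Oc3c(OCc9ccccc9)c(OCc9ccccc9)c(OCc9ccccc9)cc3Oc2c(OCc9ccccc9)cc(Oc1c(OCc9ccccc9)cc(OCc9ccccc9)cc1OCc9ccccc9)cc2OCc9ccccc9
F11 | step 8 | 2,3,4-tris(benzyloxy)-6-hydroxybenzaldehyde | O=Cc1c(O)cc(OCc9ccccc9)c(OCc9ccccc9)c1OCc9ccccc9
F12 | step 8 | 3,4,5-tris(benzyloxy)-2-formylphenyl trifluoromethanesulfonate | O=Cc1c(OS(=O)(=O)C(F)(F)F)cc(OCc9ccccc9)c(OCc9ccccc9)c1OCc9ccccc9
F13 | step 7 | 1,2,3-tris(benzyloxy)-4,5-dibromobenzene | Brc1cc(OCc9ccccc9)c(OCc9ccccc9)c(OCc9ccccc9)c1Br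
F14 | step 7 | [2,3,4-tris(benzyloxy)-6-bromophenyl]magnesium chloride | Cl[Mg]c1c(Br)cc(OCc9ccccc9)c(OCc9ccccc9)c1OCc9ccccc9
A1 | alternative 1 | hexamer with ring B as bis(methoxymethyl) ether and fourteen benzyl ethers | COCOc1cc(Oc2c(OCc3ccccc3)cc(OCc3ccccc3)cc2OCc2ccccc2)cc(OCOC)c1Oc1cc(OCc2ccccc2)c(OCc2ccccc2)c(OCc2ccccc2)c1Oc1cc(OCc2ccccc2)c(Oc2cc(OCc3ccccc3)c(OCc3ccccc3)c(OCc3ccccc3)c2Oc2cc(OCc3ccccc3)c(OCc3ccccc3)c(OCc3ccccc3)c2)c(OCc2ccccc2)c1
A2 | alternative 1 | (η5-cyclopentadienyl)[η6-1,4-dichloro-2,6-bis(methoxymethoxy)benzene]ruthenium hexafluorophosphate | COCOc1cc(Cl)cc(OCOC)c1Cl.[Ru+2].c1cc[cH-]c1.F[P-](F)(F)(F)(F)F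
A3 | alternative 1 | CDEF phenol, 3,4,5-tris(benzyloxy)-2-(3,5-bis(benzyloxy)-4-{3,4,5-tris(benzyloxy)-2-[3,4,5-tris(benzyloxy)phenoxy]phenoxy}phenoxy)phenol | Oc1cc(OCc2ccccc2)c(OCc2ccccc2)c(OCc2ccccc2)c1Oc1cc(OCc2ccccc2)c(Oc2cc(OCc3ccccc3)c(OCc3ccccc3)c(OCc3ccccc3)c2Oc2cc(OCc3ccccc3)c(OCc3ccccc3)c(OCc3ccccc3)c2)c(OCc2ccccc2)c1
A4 | alternative 2 | 2,6-bis(benzyloxy)-4-[2,4,6-tris(benzyloxy)phenoxy]phenol (identical with 12) | Oc1c(OCc2ccccc2)cc(Oc2c(OCc3ccccc3)cc(OCc3ccccc3)cc2OCc2ccccc2)cc1OCc1ccccc1
A5 | alternative 2 | (Z)-3-(dimethylamino)-2-[2,4,6-tris(benzyloxy)phenoxy]acrolein | CN(C)/C=C(/C=O)Oc1c(OCc2ccccc2)cc(OCc2ccccc2)cc1OCc1ccccc1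
A6 | alternative 2 | 1,3-bis(benzyloxy)propan-2-one | O=C(COCc1ccccc1)COCc1ccccc1
A7 | alternative 3 | hexamer with ring A as dimethyl 2,4,6-trihydroxy-5-aryloxyisophthalate | COC(=O)c1c(O)c(C(=O)OC)c(O)c(c1O)Oc1cc(OCc2ccccc2)c(Oc2cc(OCc3ccccc3)c(OCc3ccccc3)c(OCc3ccccc3)c2Oc2cc(OCc3ccccc3)c(Oc3cc(OCc4ccccc4)c(OCc4ccccc4)c(OCc4ccccc4)c3Oc3cc(OCc4ccccc4)c(OCc4ccccc4)c(OCc4ccccc4)c3)c(OCc3ccccc3)c2)c(OCc2ccccc2)c1
A8 | alternative 3 | dimethyl 2-(BCDEF-aryloxy)malonate | COC(=O)C(C(=O)OC)Oc1cc(OCc2ccccc2)c(Oc2cc(OCc3ccccc3)c(OCc3ccccc3)c(OCc3ccccc3)c2Oc2cc(OCc3ccccc3)c(Oc3cc(OCc4ccccc4)c(OCc4ccccc4)c(OCc4ccccc4)c3Oc3cc(OCc4ccccc4)c(OCc4ccccc4)c(OCc4ccccc4)c3)c(OCc3ccccc3)c2)c(OCc2ccccc2)c1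
A9 | alternative 3 | dimethyl 3-oxopentanedioate | COC(=O)CC(=O)CC(=O)OC
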